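**Plan**

- Retrosynthetic cuts: (a) the fourteen O–benzyl bonds and the gallate C–O bond; (b) lower ring C at C4–C4a (epoxide–arene closure) and O1–C2 (Mitsunobu ether); (c) upper ring C at C4–C4a (key step); (d) the upper C4–aryl bond (epoxide opening by the metalated lower ring A) and upper O1–C2 (Mitsunobu ether).
- Forward order: one resolved epoxy alcohol serves both flavan units. The open chain ArO–C2–C3–C4–Ar is assembled, upper ring C is closed oxidatively, lower ring C is grown on the phenol that this closure returns, and esterification and hydrogenolysis finish.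
- Feature used by the key step: upper C4 is a benzylic CH2 on C6 of lower ring A, ortho to O5 and O7 and para to O1 of that ring. With this O1 as a free phenol, two-electron oxidation gives a para-quinone methide whose methide carbon is C4. The O1-bound 3,5-bis(benzyloxy)phenyl group (future upper ring A) can then add through its ortho carbon C4a in a six-membered closure.
- Stereochemistry: C2 and C3 of both units (2R,3R, cis) come from a Sharpless kinetic resolution (erythro epoxy alcohol) followed by Mitsunobu inversion. Upper C4 (4β, trans to O3) is set in the key step under substrate control.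

Key step: step 8

Remark: the target is read as epigallocatechin-(4β→6)-epigallocatechin with the gallate on O3 of the lower unit (upper unit 2R,3R,4S; lower unit 2R,3R). The benzyl-protected aldehyde, phenol and gallic acid used as starting materials are taken as commercial.

**Step 1**
Reactants: 1 3,4,5-tris(benzyloxy)benzaldehyde
Product: 2 rac-1-[3,4,5-tris(benzyloxy)phenyl]prop-2-en-1-ol
Conditions: CH2=CHMgBr, THF, −78 → 0 °C; H2O quench
Reagents that add atoms: vinylmagnesium bromide, C=C[Mg]Br
Why: Grignard 1,2-addition to an aryl aldehyde; the carbinol centre is formed racemic and is resolved in step 2.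

**Step 2**
Reactants: 2 rac-1-[3,4,5-tris(benzyloxy)phenyl]prop-2-en-1-ol
Product: 3 (S)-[(2R)-oxiran-2-yl][3,4,5-tris(benzyloxy)phenyl]methanol
Conditions: Ti(OiPr)4 (0.1 equiv), L-(+)-DIPT (0.15 equiv), t-BuOOH (0.45 equiv), 4 Å MS, CH2Cl2, −20 °C
Reagents that add atoms: tert-butyl hydroperoxide, CC(C)(C)OO
Why: Sharpless kinetic resolution: with L-(+)-diisopropyl tartrate the (R)-alcohol should be epoxidised much faster than the (S)-alcohol and on the face that gives the erythro (anti) epoxy alcohol, so both stereocentres of 3 are fixed by the tartrate (the carbinol descriptor changes from R to S only because the epoxide carbon now outranks the aryl group), and stopping below half conversion keeps the enantiomeric purity of the epoxide high.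

**Step 3**
Reactants: 3 (S)-[(2R)-oxiran-2-yl][3,4,5-tris(benzyloxy)phenyl]methanol; 4 3,5-bis(benzyloxy)phenol
Product: 5 (2R)-2-{(R)-[3,5-bis(benzyloxy)phenoxy][3,4,5-tris(benzyloxy)phenyl]methyl}oxirane
Conditions: PPh3, DIAD, toluene, 0 °C → rt
Reagents that add atoms: none
Why: Mitsunobu etherification of a phenol with a secondary benzylic alcohol is an SN2 displacement of the oxyphosphonium group, so the carbinol centre is inverted (S to R) while the epoxide is untouched, which turns the erythro alcohol into the threo ether needed for a 2,3-cis flavan.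

**Step 4**
Reactants: 4 3,5-bis(benzyloxy)phenol
Product: 6 [3,5-bis(benzyloxy)phenoxy]tri(propan-2-yl)silane
Conditions: i-Pr3SiCl, imidazole, DMF, rt
Reagents that add atoms: chlorotri(propan-2-yl)silane, CC(C)[Si](Cl)(C(C)C)C(C)C
Why: Standard silylation of a phenol; the bulky silyl group masks the oxygen that becomes O1 of the lower unit and steers the metalation of step 5 to the carbon between the two benzyloxy groups.

**Step 5**
Reactants: 6 [3,5-bis(benzyloxy)phenoxy]tri(propan-2-yl)silane; 5 (2R)-2-{(R)-[3,5-bis(benzyloxy)phenoxy][3,4,5-tris(benzyloxy)phenyl]methyl}oxirane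
Product: 9 (1R,2R)-1-[3,5-bis(benzyloxy)phenoxy]-3-[2,6-bis(benzyloxy)-4-(triisopropylsilyloxy)phenyl]-1-[3,4,5-tris(benzyloxy)phenyl]propan-2-ol, via aryllithium 7 (not isolated), via arylmagnesium bromide 8 (not isolated)
Conditions: 6 (1.5 equiv), n-BuLi (1.4 equiv), THF, 0 °C → rt; MgBr2·OEt2, −20 °C; CuI (10 mol %), 5, −30 → 0 °C; H2O quench
Reagents that add atoms: none
Why: Directed ortho-metalation at the C–H flanked by two alkoxy groups, transmetalation to magnesium and copper-catalysed SN2 opening of the terminal epoxide at its CH2 carbon; no stereocentre is touched, so the epoxide carbon becomes the (R)-carbinol that is C3 of the upper unit.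

**Step 6**
Reactants: 9 (1R,2R)-1-[3,5-bis(benzyloxy)phenoxy]-3-[2,6-bis(benzyloxy)-4-(triisopropylsilyloxy)phenyl]-1-[3,4,5-tris(benzyloxy)phenyl]propan-2-ol
Product: 10 (1R,2R)-2-(benzyloxy)-1-[3,5-bis(benzyloxy)phenoxy]-3-[2,6-bis(benzyloxy)-4-(triisopropylsilyloxy)phenyl]-1-[3,4,5-tris(benzyloxy)phenyl]propane
Conditions: NaH, BnBr, Bu4NI (cat.), THF, 0 °C → rt
Reagents that add atoms: benzyl bromide, BrCc1ccccc1
Why: Williamson etherification of the secondary alkoxide under iodide catalysis; THF in place of DMF should keep the aryl silyl ether intact, and no stereocentre is involved.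

**Step 7**
Reactants: 10 (1R,2R)-2-(benzyloxy)-1-[3,5-bis(benzyloxy)phenoxy]-3-[2,6-bis(benzyloxy)-4-(triisopropylsilyloxy)phenyl]-1-[3,4,5-tris(benzyloxy)phenyl]propane
Product: 11 3,5-bis(benzyloxy)-4-{(2R,3R)-2-(benzyloxy)-3-[3,5-bis(benzyloxy)phenoxy]-3-[3,4,5-tris(benzyloxy)phenyl]propyl}phenol
Conditions: Bu4NF, AcOH, THF, 0 °C
Reagents that add atoms: none
Why: Fluoride cleavage of the aryl silyl ether, buffered with acetic acid so that no free phenoxide is present; benzyl ethers and stereocentres are unaffected.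

**Step 8**
Reactants: 11 3,5-bis(benzyloxy)-4-{(2R,3R)-2-(benzyloxy)-3-[3,5-bis(benzyloxy)phenoxy]-3-[3,4,5-tris(benzyloxy)phenyl]propyl}phenol
Product: 13 4β-[2,6-bis(benzyloxy)-4-hydroxyphenyl]-3,5,7,3′,4′,5′-hexa-O-benzyl-(−)-epigallocatechin (2R,3R; 2,3-cis; 3,4-trans), via para-quinone methide 12 (not isolated)
Conditions: undivided cell, graphite anode, Pt cathode, constant current, 2.0 F/mol, Bu4NBF4 (0.1 M), CH2Cl2/(CF3)2CHOH 4:1, 5 mM, 0 °C
Reagents that add atoms: none
Why: Proposed new method: the free phenol of 11 is by far the most easily oxidised group, so the anode should remove two electrons and two protons from it (phenoxyl radical, phenoxonium ion, loss of the benzylic C4 proton) and leave the eight benzyl ethers and the aryl alkyl ether untouched, giving para-quinone methide 12, whose methide carbon is upper C4; the closest known reaction types are the anodic conversion of para-alkylphenols into para-quinone methides that are trapped by nucleophiles and the DDQ-mediated quinone methide Friedel–Crafts cyclisation that gives aryltetralins. Hexafluoropropan-2-ol hydrogen-bonds to the dienone oxygen, and the ortho carbon of the 3,5-bis(benzyloxy)phenyl ether adds to C4 (6-exo-trig 1,6-addition, an intramolecular Friedel–Crafts alkylation), forming C4–C4a and closing upper ring C with rearomatisation of both rings. The new stereocentre C4 is set by the substrate: in the half-chair transition state the C2 aryl group is equatorial, the C3 benzyloxy group axial, and the dienone ring takes the pseudo-axial position anti to O3 and away from the peri benzyloxy group on C5, which gives the 3,4-trans (4β) isomer. The step needs chemoselectivity (only the phenol is oxidised; the charge is limited because the product is again a phenol, although its C4–H bond lies in the plane of the doubly ortho-substituted ring and is not aligned for a second quinone methide formation) and ring-size selectivity (six-membered closure by the triply oxygen-activated ring A carbon in preference to five-membered closure by ring B); the two ortho carbons of the ether ring are equivalent, so no regioisomer can arise.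

**Step 9**
Reactants: 13 4β-[2,6-bis(benzyloxy)-4-hydroxyphenyl]-3,5,7,3′,4′,5′-hexa-O-benzyl-(−)-epigallocatechin; 3 (S)-[(2R)-oxiran-2-yl][3,4,5-tris(benzyloxy)phenyl]methanol
Product: 14 ether of 13 that carries the (R)-[(2R)-oxiran-2-yl][3,4,5-tris(benzyloxy)phenyl]methyl group on the phenolic oxygen
Conditions: PPh3, DIAD, toluene, 0 °C → rt
Reagents that add atoms: none
Why: Second Mitsunobu etherification with the same epoxy alcohol; SN2 inversion at the carbinol carbon (S to R) sets C2 of the lower unit, and the only acidic group in 13 is the unhindered phenol.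

**Step 10**
Reactants: 14 ether of 13 that carries the (R)-[(2R)-oxiran-2-yl][3,4,5-tris(benzyloxy)phenyl]methyl group on the phenolic oxygen
Product: 15 undeca-O-benzyl epigallocatechin-(4β→6)-epigallocatechin with free 3-OH on the lower unit (upper unit 3-O-benzyl; both units 2R,3R)
Conditions: AuCl3 (5 mol %), AgOTf (15 mol %), CH2Cl2, 0 °C → rt
Reagents that add atoms: none
Why: Gold-catalysed epoxide–arene cycloalkylation (intramolecular Friedel–Crafts alkylation, 6-endo attack of an ortho carbon of the aryl ether on the unsubstituted epoxide carbon), a known way to close ring C of benzyl-protected catechins; C2 and C3 of the lower unit keep the configuration of 14 (2,3-cis), and since both ortho carbons are equivalent the upper unit ends on C6 of the lower unit.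

**Step 11**
Reactants: 15 undeca-O-benzyl epigallocatechin-(4β→6)-epigallocatechin with free 3-OH on the lower unit; 16 3,4,5-tris(benzyloxy)benzoic acid
Product: 17 tetradeca-O-benzyl epigallocatechin-(4β→6)-epigallocatechin 3-O-gallate (ester on O3 of the lower unit)
Conditions: DCC, DMAP, CH2Cl2, rt
Reagents that add atoms: none
Why: Steglich esterification of the axial secondary 3-hydroxyl group, the only free hydroxyl group in 15, with retention at C3.

**Step 12**
Reactants: 17 tetradeca-O-benzyl epigallocatechin-(4β→6)-epigallocatechin 3-O-gallate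
Product: 18 epigallocatechin-(4β→6)-epigallocatechin 3-O-gallate (gallate on the lower unit; CNP0204196.2)
Conditions: H2 (1 atm), Pd(OH)2/C, THF/MeOH/H2O, rt
Reagents that add atoms: none
Why: Catalytic hydrogenolysis of all fourteen benzyl ethers under neutral conditions, to which the ester, the interflavan bond, the ring C ether bonds and the stereocentres should be stable.

**Compound list**

1 | 3,4,5-tris(benzyloxy)benzaldehyde | O=Cc1cc(OCc2ccccc2)c(OCc2ccccc2)c(OCc2ccccc2)c1 | starting material
2 | rac-1-[3,4,5-tris(benzyloxy)phenyl]prop-2-en-1-ol | C=CC(O)c1cc(OCc2ccccc2)c(OCc2ccccc2)c(OCc2ccccc2)c1 | intermediate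
3 | (S)-[(2R)-oxiran-2-yl][3,4,5-tris(benzyloxy)phenyl]methanol | O[C@@H](c1cc(OCc2ccccc2)c(OCc2ccccc2)c(OCc2ccccc2)c1)[C@H]1CO1 | intermediate
4 | 3,5-bis(benzyloxy)phenol | Oc1cc(OCc2ccccc2)cc(OCc2ccccc2)c1 | starting material
5 | (2R)-2-{(R)-[3,5-bis(benzyloxy)phenoxy][3,4,5-tris(benzyloxy)phenyl]methyl}oxirane | O(c1cc(OCc2ccccc2)cc(OCc2ccccc2)c1)[C@H](c1cc(OCc2ccccc2)c(OCc2ccccc2)c(OCc2ccccc2)c1)[C@H]1CO1 | intermediate
6 | [3,5-bis(benzyloxy)phenoxy]tri(propan-2-yl)silane | CC(C)[Si](Oc1cc(OCc2ccccc2)cc(OCc2ccccc2)c1)(C(C)C)C(C)C | intermediate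
7 | [2,6-bis(benzyloxy)-4-(triisopropylsilyloxy)phenyl]lithium (not isolated) | [Li]c1c(OCc2ccccc2)cc(O[Si](C(C)C)(C(C)C)C(C)C)cc1OCc1ccccc1 | intermediate
8 | [2,6-bis(benzyloxy)-4-(triisopropylsilyloxy)phenyl]magnesium bromide (not isolated) | Br[Mg]c1c(OCc2ccccc2)cc(O[Si](C(C)C)(C(C)C)C(C)C)cc1OCc1ccccc1 | intermediate
9 | (1R,2R)-1-[3,5-bis(benzyloxy)phenoxy]-3-[2,6-bis(benzyloxy)-4-(triisopropylsilyloxy)phenyl]-1-[3,4,5-tris(benzyloxy)phenyl]propan-2-ol | O(c1cc(OCc2ccccc2)cc(OCc2ccccc2)c1)[C@H](c1cc(OCc2ccccc2)c(OCc2ccccc2)c(OCc2ccccc2)c1)[C@H](O)Cc1c(OCc2ccccc2)cc(O[Si](C(C)C)(C(C)C)C(C)C)cc1OCc1ccccc1 | intermediate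
10 | (1R,2R)-2-(benzyloxy)-1-[3,5-bis(benzyloxy)phenoxy]-3-[2,6-bis(benzyloxy)-4-(triisopropylsilyloxy)phenyl]-1-[3,4,5-tris(benzyloxy)phenyl]propane | O(c1cc(OCc2ccccc2)cc(OCc2ccccc2)c1)[C@H](c1cc(OCc2ccccc2)c(OCc2ccccc2)c(OCc2ccccc2)c1)[C@H](OCc1ccccc1)Cc1c(OCc2ccccc2)cc(O[Si](C(C)C)(C(C)C)C(C)C)cc1OCc1ccccc1 | intermediate
11 | 3,5-bis(benzyloxy)-4-{(2R,3R)-2-(benzyloxy)-3-[3,5-bis(benzyloxy)phenoxy]-3-[3,4,5-tris(benzyloxy)phenyl]propyl}phenol | O(c1cc(OCc2ccccc2)cc(OCc2ccccc2)c1)[C@H](c1cc(OCc2ccccc2)c(OCc2ccccc2)c(OCc2ccccc2)c1)[C@H](OCc1ccccc1)Cc1c(OCc2ccccc2)cc(O)cc1OCc1ccccc1 | intermediate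
12 | 3,5-bis(benzyloxy)-4-{(2R,3R)-2-(benzyloxy)-3-[3,5-bis(benzyloxy)phenoxy]-3-[3,4,5-tris(benzyloxy)phenyl]propylidene}cyclohexa-2,5-dien-1-one (para-quinone methide, not isolated) | O(c1cc(OCc2ccccc2)cc(OCc2ccccc2)c1)[C@H](c1cc(OCc2ccccc2)c(OCc2ccccc2)c(OCc2ccccc2)c1)[C@H](OCc1ccccc1)C=C1C(OCc2ccccc2)=CC(=O)C=C1OCc1ccccc1 | intermediate
13 | 4β-[2,6-bis(benzyloxy)-4-hydroxyphenyl]-3,5,7,3′,4′,5′-hexa-O-benzyl-(−)-epigallocatechin (2R,3R; 2,3-cis; 3,4-trans) | Oc1cc(OCc2ccccc2)c(c(OCc2ccccc2)c1)[C@H]1c2c(OCc3ccccc3)cc(OCc3ccccc3)cc2O[C@H](c2cc(OCc3ccccc3)c(OCc3ccccc3)c(OCc3ccccc3)c2)[C@@H]1OCc1ccccc1 | intermediate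
14 | ether of 13 that carries the (R)-[(2R)-oxiran-2-yl][3,4,5-tris(benzyloxy)phenyl]methyl group on the phenolic oxygen | O(c1cc(OCc2ccccc2)c(c(OCc2ccccc2)c1)[C@H]1c2c(OCc3ccccc3)cc(OCc3ccccc3)cc2O[C@H](c2cc(OCc3ccccc3)c(OCc3ccccc3)c(OCc3ccccc3)c2)[C@@H]1OCc1ccccc1)[C@H](c1cc(OCc2ccccc2)c(OCc2ccccc2)c(OCc2ccccc2)c1)[C@H]1CO1 | intermediate
15 | undeca-O-benzyl epigallocatechin-(4β→6)-epigallocatechin with free 3-OH on the lower unit (upper unit 3-O-benzyl; both units 2R,3R) | O[C@@H]1Cc2c(cc(OCc3ccccc3)c([C@H]3c4c(OCc5ccccc5)cc(OCc5ccccc5)cc4O[C@H](c4cc(OCc5ccccc5)c(OCc5ccccc5)c(OCc5ccccc5)c4)[C@@H]3OCc3ccccc3)c2OCc2ccccc2)O[C@@H]1c1cc(OCc2ccccc2)c(OCc2ccccc2)c(OCc2ccccc2)c1 | intermediate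
16 | 3,4,5-tris(benzyloxy)benzoic acid | OC(=O)c1cc(OCc2ccccc2)c(OCc2ccccc2)c(OCc2ccccc2)c1 | starting material
17 | tetradeca-O-benzyl epigallocatechin-(4β→6)-epigallocatechin 3-O-gallate (ester on O3 of the lower unit) | O=C(O[C@@H]1Cc2c(cc(OCc3ccccc3)c([C@H]3c4c(OCc5ccccc5)cc(OCc5ccccc5)cc4O[C@H](c4cc(OCc5ccccc5)c(OCc5ccccc5)c(OCc5ccccc5)c4)[C@@H]3OCc3ccccc3)c2OCc2ccccc2)O[C@@H]1c1cc(OCc2ccccc2)c(OCc2ccccc2)c(OCc2ccccc2)c1)c1cc(OCc2ccccc2)c(OCc2ccccc2)c(OCc2ccccc2)c1 | intermediate
18 | epigallocatechin-(4β→6)-epigallocatechin 3-O-gallate (gallate on the lower unit; CNP0204196.2) | O=C(O[C@@H]1Cc2c(cc(O)c([C@H]3c4c(O)cc(O)cc4O[C@H](c4cc(O)c(O)c(O)c4)[C@@H]3O)c2O)O[C@@H]1c1cc(O)c(O)c(O)c1)c1cc(O)c(O)c(O)c1 | target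

**Step count and risks**

Total: 12 steps. Longest linear sequence: 11 steps (1 → 2 → 3 → 5 → 9 → 10 → 11 → 13 → 14 → 15 → 17 → 18); step 4 is a one-step branch, and epoxy alcohol 3 is used twice (steps 3 and 9).

Steps most likely to fail:

1. Step 8 (anodic closure of upper ring C). What may go wrong: further oxidation of the product phenol once 11 is depleted (including oxidative loss of the flavanyl group from the phenoxonium ion), oxidation of benzyl aryl ethers if the anode potential drifts upward, or intermolecular capture of the quinone methide. The fallback uses known chemistry, sets out from 5 and comes back at 13; it closes upper ring C first and forms the C4–aryl bond afterwards. Gold-catalysed cycloalkylation of 5 (AuCl3, AgOTf, CH2Cl2; the reaction type of step 10) should give 5,7,3′,4′,5′-penta-O-benzyl-(−)-epigallocatechin F1. NaH and BnBr then give 3,5,7,3′,4′,5′-hexa-O-benzyl-(−)-epigallocatechin F2. DDQ with 2-ethoxyethanol in CH2Cl2 oxidises the benzylic C4–H bond to the 4β-(2-ethoxyethoxy) hexa-O-benzyl-epigallocatechin F3. TMSOTf at −78 °C ionises F3, and silyl ether 6 should attack the flavan-4-yl cation anti to O3 through its carbon between the two benzyloxy groups (the other two ring carbons are shielded by the triisopropylsilyl group), giving the triisopropylsilyl ether of 13 F4. Bu4NF/AcOH then frees phenol 13.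

2. Step 5 (metalation and epoxide opening). What may go wrong: deprotonation of a benzylic OCH2 group (followed by Wittig rearrangement) or of a ring carbon next to the silyl ether competes with the wanted lithiation, so that wrong or rearranged aryl groups are carried into the epoxide opening. The fallback sets out from 6 and comes back at 7; it replaces deprotonation by halogen–metal exchange. NBS in CH2Cl2 at −78 °C should brominate 6 at the carbon para to, and remote from, the bulky silyl ether to give 2-bromo-1,3-bis(benzyloxy)-5-(triisopropylsilyloxy)benzene F5 (recognisable by its symmetry). n-BuLi in THF at −78 °C exchanges bromine for lithium faster than any C–H is deprotonated and gives aryllithium 7, which is carried on as in step 5.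

3. Step 10 (gold-catalysed closure of lower ring C). What may go wrong: ionisation of the benzylic C2–O bond of the new ether by the Lewis acid (loss of the aryl ether or scrambling at C2 of the lower unit), attack of the arene at the internal epoxide carbon (five-membered ring), or acid-induced cleavage of the interflavan bond. The fallback sets out from 13 and comes back at 15; it closes the ring by an anionic instead of a cationic path. NBS (1 equiv, CH2Cl2, −78 °C) should brominate the phenol ring of 13 ortho to the hydroxyl group, giving the ortho-bromophenol of 13 F6. Mitsunobu etherification with 3 as in step 9 gives the bromo analogue of epoxy ether 14 F7. MgBr2·OEt2 opens the epoxide at its CH2 carbon to the bromohydrin, held in the flask as the bromomagnesium alkoxide of the bromohydrin F8. n-BuLi at −78 °C then exchanges the aryl bromine, and the aryllithium displaces the primary bromide (Parham cyclialkylation, six-membered SN2 closure); aqueous work-up gives 15.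

**Further compounds**

F1 | step 8 | 5,7,3′,4′,5′-penta-O-benzyl-(−)-epigallocatechin | O[C@@H]1Cc2c(OCc3ccccc3)cc(OCc3ccccc3)cc2O[C@@H]1c1cc(OCc2ccccc2)c(OCc2ccccc2)c(OCc2ccccc2)c1
F2 | step 8 | 3,5,7,3′,4′,5′-hexa-O-benzyl-(−)-epigallocatechin | O(Cc1ccccc1)[C@@H]1Cc2c(OCc3ccccc3)cc(OCc3ccccc3)cc2O[C@@H]1c1cc(OCc2ccccc2)c(OCc2ccccc2)c(OCc2ccccc2)c1
F3 | step 8 | 4β-(2-ethoxyethoxy)-3,5,7,3′,4′,5′-hexa-O-benzyl-(−)-epigallocatechin | CCOCCO[C@H]1c2c(OCc3ccccc3)cc(OCc3ccccc3)cc2O[C@H](c2cc(OCc3ccccc3)c(OCc3ccccc3)c(OCc3ccccc3)c2)[C@@H]1OCc1ccccc1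
F4 | step 8 | triisopropylsilyl ether of 13 | CC(C)[Si](C(C)C)(C(C)C)Oc1cc(OCc2ccccc2)c(c(OCc2ccccc2)c1)[C@H]1c2c(OCc3ccccc3)cc(OCc3ccccc3)cc2O[C@H](c2cc(OCc3ccccc3)c(OCc3ccccc3)c(OCc3ccccc3)c2)[C@@H]1OCc1ccccc1
F5 | step 5 | 2-bromo-1,3-bis(benzyloxy)-5-(triisopropylsilyloxy)benzene | Brc1c(OCc2ccccc2)cc(O[Si](C(C)C)(C(C)C)C(C)C)cc1OCc1ccccc1
F6 | step 10 | ortho-bromophenol of 13 (bromine next to the phenolic hydroxyl group) | Oc1c(Br)c(OCc2ccccc2)c(c(OCc2ccccc2)c1)[C@H]1c2c(OCc3ccccc3)cc(OCc3ccccc3)cc2O[C@H](c2cc(OCc3ccccc3)c(OCc3ccccc3)c(OCc3ccccc3)c2)[C@@H]1OCc1ccccc1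
F7 | step 10 | bromo analogue of epoxy ether 14 | O(c1c(Br)c(OCc2ccccc2)c(c(OCc2ccccc2)c1)[C@H]1c2c(OCc3ccccc3)cc(OCc3ccccc3)cc2O[C@H](c2cc(OCc3ccccc3)c(OCc3ccccc3)c(OCc3ccccc3)c2)[C@@H]1OCc1ccccc1)[C@H](c1cc(OCc2ccccc2)c(OCc2ccccc2)c(OCc2ccccc2)c1)[C@H]1CO1
F8 | step 10 | bromomagnesium alkoxide of the bromohydrin from F7 | O(c1c(Br)c(OCc2ccccc2)c(c(OCc2ccccc2)c1)[C@H]1c2c(OCc3ccccc3)cc(OCc3ccccc3)cc2O[C@H](c2cc(OCc3ccccc3)c(OCc3ccccc3)c(OCc3ccccc3)c2)[C@@H]1OCc1ccccc1)[C@H](c1cc(OCc2ccccc2)c(OCc2ccccc2)c(OCc2ccccc2)c1)[C@H](O[Mg]Br)CBr
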